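**Retrosynthetic overview**
1. Target ⇐ asymmetric dihydroxylation of a prenyl terminus in the last step. The five-carbon tail is grown on the isopropenyl group of a p-menthene core (allylic oxidation, catalytic asymmetric allylboration, cross-metathesis); the acetate and the two angelates are put on one at a time.
2. Chlorohydrin ⇐ ring epoxide: hydroxyl-directed epoxidation of the cyclohexene, then trans-diaxial opening by chloride.
3. Cyclohexene (the only ring, formed once) ⇐ SmI2 pinacol cyclisation of an acyclic C10 (Z)-ene-dial. The bond between the two carbinol carbons (future CH–OAc and ring CH–O-angeloyl) is made, and both are set cis to each other and to the isopropenyl group.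
4. Enabling feature: the ring's C(CH3)(OH)–CHCl pair is carried as a (Z)-trisubstituted C=C. It holds the two formyl carbons 1,6 and cis (only a six-membered ring can close), makes one of them an enal with a fixed s-trans geometry, and later relays the new stereocentres to the chlorohydrin.
5. Ene-dial ⇐ furan-2(5H)-one: Rh-catalysed asymmetric isopropenyl addition (sets the ring carbon that bears the side chain), lactol, Still–Gennari olefination, reduction, double oxidation.

Key step: step 6

Remark on the chemistry: locants used in the text are C1 (ring CH bearing the side chain), C2 (ring CH2), C3 (CHCl), C4 (C(CH3)OH), C5 (CH–OAc), C6 (ring CH–O-angeloyl), C7 (exocyclic methylene carbon), C8 (side-chain CH–O-angeloyl), C9 (CH2), C10 (CHOH), C11 (C(CH3)2OH); angeloyl = (2Z)-2-methylbut-2-enoyl.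

**Step 1**
Reactants: 1 furan-2(5H)-one; 2 2-isopropenyl-4,4,5,5-tetramethyl-1,3,2-dioxaborolane
Product: 3 (4R)-4-(prop-1-en-2-yl)oxolan-2-one
Conditions: [Rh(cod)OH]2 (2.5 mol %), (R)-BINAP (6 mol %), K3PO4 (0.5 equiv), dioxane/H2O 10:1, 60 °C
Reagents that add atoms: none
Why: Hayashi–Miyaura rhodium-catalysed asymmetric 1,4-addition of an alkenylboronate to an unsaturated lactone, in which the (R)-BINAP–Rh–isopropenyl species adds to the enantioface that gives the (R)-β-substituted product (the sense known for cyclic enones and unsaturated lactones) and so sets C1.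

**Step 2**
Reactants: 3 (4R)-4-(prop-1-en-2-yl)oxolan-2-one
Product: 4 (4R)-4-(prop-1-en-2-yl)oxolan-2-ol
Conditions: DIBAL-H (1.05 equiv), CH2Cl2, −78 °C; aq. KNa tartrate
Reagents that add atoms: none
Why: Partial hydride reduction of a γ-lactone stops at the aluminium hemiacetal at low temperature and should give the lactol (anomeric mixture, of no consequence) without touching C1.

**Step 3**
Reactants: 4 (4R)-4-(prop-1-en-2-yl)oxolan-2-ol; 5 ethyl 2-[bis(2,2,2-trifluoroethoxy)phosphoryl]propanoate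
Product: 6 ethyl (2Z,5R)-5-(hydroxymethyl)-2,6-dimethylhepta-2,6-dienoate
Conditions: 5 (1.5 equiv), KN(SiMe3)2 (2.5 equiv), 18-crown-6 (4 equiv), THF, −78 °C; aq. NH4Cl
Reagents that add atoms: none
Why: Still–Gennari olefination on the open hydroxy-aldehyde form of the lactol, where the electron-poor phosphonate eliminates quickly from the kinetic adduct under dissociating potassium/crown conditions and should give the (Z)-2-methyl enoate with the ester carbon cis to the chain, the geometry the ring closure needs.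

**Step 4**
Reactants: 6 ethyl (2Z,5R)-5-(hydroxymethyl)-2,6-dimethylhepta-2,6-dienoate
Product: 7 (2Z,5R)-5-(hydroxymethyl)-2,6-dimethylhepta-2,6-dien-1-ol
Conditions: DIBAL-H (3.5 equiv), CH2Cl2, −78 to 0 °C; aq. KNa tartrate
Reagents that add atoms: none
Why: 1,2-Reduction of the enoate by DIBAL-H should give the (Z)-allylic alcohol without isomerising the trisubstituted alkene (ester-to-alcohol reduction).

**Step 5**
Reactants: 7 (2Z,5R)-5-(hydroxymethyl)-2,6-dimethylhepta-2,6-dien-1-ol
Product: 8 (2Z,5R)-2-methyl-5-(prop-1-en-2-yl)hex-2-enedial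
Conditions: Dess–Martin periodinane (2.5 equiv), pyridine (5 equiv), CH2Cl2, 0 °C; crude 8 used at once
Reagents that add atoms: none
Why: Dess–Martin oxidation converts both primary alcohols to aldehydes under buffered, non-enolising conditions, which should keep the Z-enal geometry and the α-isopropenyl stereocentre C1 intact as long as 8 is not purified.

**Step 6**
Reactants: 8 (2Z,5R)-2-methyl-5-(prop-1-en-2-yl)hex-2-enedial
Product: 9 (1S,2R,6R)-3-methyl-6-(prop-1-en-2-yl)cyclohex-3-ene-1,2-diol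
Conditions: SmI2 (2.5 equiv, 0.1 M in THF), THF, −78 °C, slow addition of 8 (final 0.01 M); aq. NH4Cl
Reagents that add atoms: none
Why: SmI2 (divalent samarium) gives one electron to the more easily reduced enal carbonyl, the trivalent-samarium dienyl ketyl binds the second formyl oxygen, its carbinyl carbon adds to that carbonyl carbon and a second electron gives the samarium diolate, protonated on work-up (intramolecular pinacol coupling; closest known reaction type: SmI2 cyclisation of 1,6-dialdehydes to cis-cyclohexane-1,2-diols). The six-membered carbocycle closes by 6-exo-trig attack of the ketyl carbon on C=O in a half-chair whose endocyclic cis double bond is the (Z)-alkene already present. The diol is cis because both oxygens sit on one samarium while the C–C bond forms. The oxygen of the (Z)-2-methylenal has to stay s-trans (exo, next to the methyl group, since the endo position collides with the cis chain), so it becomes pseudoequatorial at C5 and the samarium bridge then puts the new C6–O bond axial; at C6 the isopropenyl group on C1 takes the Felkin–Anh position anti to the forming bond (equatorial), and an equatorial C1 substituent beside an axial C6–O is cis, which gives the all-cis (1S,2R,6R) array. The step needs ring closure to beat intermolecular pinacol or γ,γ-coupling and conjugate reduction of the enal; this is secured by high dilution, the absence of a proton source, the Z geometry that holds the two carbonyl carbons within bonding distance, and the fact that attack through the γ-carbon of the ketyl would give a four-membered ring.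

**Step 7**
Reactants: 9 (1S,2R,6R)-3-methyl-6-(prop-1-en-2-yl)cyclohex-3-ene-1,2-diol
Product: 10 (1S,2S,3S,4R,6R)-1-methyl-4-(prop-1-en-2-yl)-7-oxabicyclo[4.1.0]heptane-2,3-diol
Conditions: VO(acac)2 (5 mol %), t-BuOOH (1.3 equiv), CH2Cl2, 0 °C
Reagents that add atoms: tert-butyl hydroperoxide, CC(C)(C)OO
Why: Vanadium-catalysed hydroxyl-directed epoxidation delivers the peroxide oxygen from vanadium bound to the allylic C5 hydroxyl (helped by the cis C6 hydroxyl), so the ring alkene should be epoxidised on the hydroxyl-bearing face, setting the C3 and C4 oxygen cis to the diol, while the undirected isopropenyl alkene is left.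

**Step 8**
Reactants: 10 (1S,2S,3S,4R,6R)-1-methyl-4-(prop-1-en-2-yl)-7-oxabicyclo[4.1.0]heptane-2,3-diol
Product: 11 (1S,2S,3S,4S,6R)-4-chloro-3-methyl-6-(prop-1-en-2-yl)cyclohexane-1,2,3-triol
Conditions: Et2NH2Cl (3 equiv), Ti(OiPr)4 (1.5 equiv), CH2Cl2, 25 °C; aq. tartaric acid
Reagents that add atoms: diethylammonium chloride, CC[NH2+]CC.[Cl-]
Why: Titanium-assisted opening of a 2,3-epoxy alcohol, in which chloride attacks the secondary carbon distal to the chelating C5 hydroxyl (C3) with inversion in a trans-diaxial (Fürst–Plattner) opening that leads straight to the chair with an equatorial isopropenyl group, giving axial chlorine at C3 trans to the axial tertiary hydroxyl at C4.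

**Step 9**
Reactants: 11 (1S,2S,3S,4S,6R)-4-chloro-3-methyl-6-(prop-1-en-2-yl)cyclohexane-1,2,3-triol
Product: 13 (1S,2S,3S,4S,6R)-4-chloro-3-methyl-6-(prop-1-en-2-yl)cyclohexane-1,2,3-triol 2-acetate, via stannylene acetal 12 (not isolated)
Conditions: Bu2SnO (1.1 equiv), toluene, reflux (Dean–Stark); then AcCl (1.05 equiv), 0 °C
Reagents that add atoms: acetyl chloride, CC(=O)Cl; dibutyltin oxide, CCCC[Sn](=O)CCCC (its atoms are in 12 only)
Why: Regioselective acylation of a cis-1,2-diol through its dibutylstannylene acetal, which activates the equatorial oxygen (C5–O) over the axial C6–O and leaves the tertiary C4 hydroxyl untouched, so no stereocentre changes.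

**Step 10**
Reactants: 13 (1S,2S,3S,4S,6R)-4-chloro-3-methyl-6-(prop-1-en-2-yl)cyclohexane-1,2,3-triol 2-acetate; 14 angelic acid
Product: 15 (1S,2S,3S,4S,6R)-4-chloro-3-methyl-6-(prop-1-en-2-yl)cyclohexane-1,2,3-triol 2-acetate 1-[(2Z)-2-methylbut-2-enoate]
Conditions: 14 (3 equiv), 2,4,6-Cl3C6H2COCl (3 equiv), Et3N (6 equiv), toluene, 25 °C; then 13, 80 °C
Reagents that add atoms: none
Why: Yamaguchi-type esterification through the angelic 2,4,6-trichlorobenzoic mixed anhydride, an acyl donor that should transfer the (Z)-2-methylbut-2-enoyl group to the hindered axial C6 hydroxyl without Z-to-E isomerisation, the tertiary hydroxyl being inert.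

**Step 11**
Reactants: 15 (1S,2S,3S,4S,6R)-4-chloro-3-methyl-6-(prop-1-en-2-yl)cyclohexane-1,2,3-triol 2-acetate 1-[(2Z)-2-methylbut-2-enoate]
Product: 17 (1S,2S,3S,4S,6R)-4-chloro-3-methyl-6-(3-oxoprop-1-en-2-yl)cyclohexane-1,2,3-triol 2-acetate 1-[(2Z)-2-methylbut-2-enoate], via allylic alcohol 16 (not isolated)
Conditions: SeO2 (0.5 equiv), t-BuOOH (3 equiv), salicylic acid (0.1 equiv), CH2Cl2, 25 °C; then MnO2 (15 equiv), CH2Cl2
Reagents that add atoms: tert-butyl hydroperoxide, CC(C)(C)OO
Why: Riley allylic oxidation (ene reaction then [2,3]-shift) of the 1,1-disubstituted alkene should occur at its methyl group rather than at the ring methine, and MnO2 takes the allylic alcohol on to the 2-substituted acrolein, while the electron-poor angelate alkene does not react.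

**Step 12**
Reactants: 17 (1S,2S,3S,4S,6R)-4-chloro-3-methyl-6-(3-oxoprop-1-en-2-yl)cyclohexane-1,2,3-triol 2-acetate 1-[(2Z)-2-methylbut-2-enoate]; 18 2-allyl-4,4,5,5-tetramethyl-1,3,2-dioxaborolane
Product: 19 (1S,2S,3S,4S,6R)-4-chloro-6-[(3S)-3-hydroxyhexa-1,5-dien-2-yl]-3-methylcyclohexane-1,2,3-triol 2-acetate 1-[(2Z)-2-methylbut-2-enoate]
Conditions: 18 (1.5 equiv), (S)-TRIP [(S)-3,3′-bis(2,4,6-triisopropylphenyl)-1,1′-binaphthyl-2,2′-diyl hydrogen phosphate] (5 mol %), 4 Å MS, toluene, −30 °C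
Reagents that add atoms: none
Why: Chiral phosphoric acid-catalysed allylboration of the enal through a chair six-membered transition state, with the catalyst antipode chosen so that allyl is delivered to the Si face of the aldehyde, which should set C8 as S under catalyst control.

**Step 13**
Reactants: 19 (1S,2S,3S,4S,6R)-4-chloro-6-[(3S)-3-hydroxyhexa-1,5-dien-2-yl]-3-methylcyclohexane-1,2,3-triol 2-acetate 1-[(2Z)-2-methylbut-2-enoate]; 14 angelic acid
Product: 20 (1S,2S,3S,4S,6R)-4-chloro-3-methyl-6-[(3S)-3-{[(2Z)-2-methylbut-2-enoyl]oxy}hexa-1,5-dien-2-yl]cyclohexane-1,2,3-triol 2-acetate 1-[(2Z)-2-methylbut-2-enoate]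
Conditions: 14 (2 equiv), 2,4,6-Cl3C6H2COCl (2 equiv), Et3N (4 equiv), toluene, 25 °C; then 19, 60 °C
Reagents that add atoms: none
Why: The same mixed-anhydride (Yamaguchi-type) angeloylation, now on the less hindered secondary C8 hydroxyl with retention of its configuration, the tertiary hydroxyl again staying free.

**Step 14**
Reactants: 20 (1S,2S,3S,4S,6R)-4-chloro-3-methyl-6-[(3S)-3-{[(2Z)-2-methylbut-2-enoyl]oxy}hexa-1,5-dien-2-yl]cyclohexane-1,2,3-triol 2-acetate 1-[(2Z)-2-methylbut-2-enoate]; 21 2-methylbut-2-ene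
Product: 22 (1S,2S,3S,4S,6R)-4-chloro-3-methyl-6-[(3S)-6-methyl-3-{[(2Z)-2-methylbut-2-enoyl]oxy}hepta-1,5-dien-2-yl]cyclohexane-1,2,3-triol 2-acetate 1-[(2Z)-2-methylbut-2-enoate]
Conditions: second-generation Grubbs catalyst (H2IMes)(PCy3)Cl2Ru=CHPh (5 mol %), 21 (20 equiv), CH2Cl2, 40 °C
Reagents that add atoms: none
Why: Olefin cross-metathesis of the monosubstituted alkene with 2-methylbut-2-ene should install the trisubstituted prenyl terminus, since the hindered 1,1-disubstituted alkene and the conjugated trisubstituted angelate alkenes are not metathesis partners under these conditions.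

**Step 15**
Reactants: 22 (1S,2S,3S,4S,6R)-4-chloro-3-methyl-6-[(3S)-6-methyl-3-{[(2Z)-2-methylbut-2-enoyl]oxy}hepta-1,5-dien-2-yl]cyclohexane-1,2,3-triol 2-acetate 1-[(2Z)-2-methylbut-2-enoate]
Product: 23 (1S,2S,3S,4S,6R)-4-chloro-6-[(3S,5R)-5,6-dihydroxy-6-methyl-3-{[(2Z)-2-methylbut-2-enoyl]oxy}hept-1-en-2-yl]-3-methylcyclohexane-1,2,3-triol 2-acetate 1-[(2Z)-2-methylbut-2-enoate]
Conditions: OsO4 (2 mol %), (DHQD)2PHAL (8 mol %), N-methylmorpholine N-oxide (1.3 equiv), acetone/H2O 10:1, 0 °C, slow addition of 22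
Reagents that add atoms: N-methylmorpholine N-oxide, C[N+]1([O-])CCOCC1; water, O
Why: Sharpless asymmetric dihydroxylation run with the amine oxide as oxidant (no carbonate base, so the chlorohydrin and the esters see no alkali), in which the electron-rich prenyl alkene should react much faster than the hindered 1,1-disubstituted and the electron-poor angelate alkenes and the dihydroquinidine ligand delivers both oxygens to the face that gives the 10R carbinol, as it does for other prenyl termini.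

**Compound list**
1 | furan-2(5H)-one | O=C1C=CCO1 | starting material
2 | 2-isopropenyl-4,4,5,5-tetramethyl-1,3,2-dioxaborolane | C=C(C)B1OC(C)(C)C(C)(C)O1 | starting material
3 | (4R)-4-(prop-1-en-2-yl)oxolan-2-one | C=C(C)[C@H]1CC(=O)OC1 | intermediate
4 | (4R)-4-(prop-1-en-2-yl)oxolan-2-ol (both anomers) | C=C(C)[C@H]1CC(O)OC1 | intermediate
5 | ethyl 2-[bis(2,2,2-trifluoroethoxy)phosphoryl]propanoate | CCOC(=O)C(C)P(=O)(OCC(F)(F)F)OCC(F)(F)F | starting material
6 | ethyl (2Z,5R)-5-(hydroxymethyl)-2,6-dimethylhepta-2,6-dienoate | C=C(C)[C@@H](C/C=C(C)\C(=O)OCC)CO | intermediate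
7 | (2Z,5R)-5-(hydroxymethyl)-2,6-dimethylhepta-2,6-dien-1-ol | C=C(C)[C@@H](C/C=C(C)\CO)CO | intermediate
8 | (2Z,5R)-2-methyl-5-(prop-1-en-2-yl)hex-2-enedial | C=C(C)[C@@H](C/C=C(C)\C=O)C=O | intermediate
9 | (1S,2R,6R)-3-methyl-6-(prop-1-en-2-yl)cyclohex-3-ene-1,2-diol | C=C(C)[C@H]1CC=C(C)[C@@H](O)[C@H]1O | intermediate
10 | (1S,2S,3S,4R,6R)-1-methyl-4-(prop-1-en-2-yl)-7-oxabicyclo[4.1.0]heptane-2,3-diol | C=C(C)[C@H]1C[C@H]2O[C@@]2(C)[C@@H](O)[C@H]1O | intermediate
11 | (1S,2S,3S,4S,6R)-4-chloro-3-methyl-6-(prop-1-en-2-yl)cyclohexane-1,2,3-triol | C=C(C)[C@H]1C[C@H](Cl)[C@@](C)(O)[C@@H](O)[C@H]1O | intermediate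
12 | 1,2-O-dibutylstannylene acetal of 11 (2,2-dibutyl-1,3,2-dioxastannolane fused at the cis secondary diol) | C=C(C)[C@H]1C[C@H](Cl)[C@@](C)(O)[C@H]2O[Sn](CCCC)(CCCC)O[C@@H]12 | intermediate (not isolated)
13 | (1S,2S,3S,4S,6R)-4-chloro-3-methyl-6-(prop-1-en-2-yl)cyclohexane-1,2,3-triol 2-acetate | C=C(C)[C@H]1C[C@H](Cl)[C@@](C)(O)[C@@H](OC(C)=O)[C@H]1O | intermediate
14 | angelic acid, (2Z)-2-methylbut-2-enoic acid | C/C=C(/C)C(=O)O | starting material
15 | (1S,2S,3S,4S,6R)-4-chloro-3-methyl-6-(prop-1-en-2-yl)cyclohexane-1,2,3-triol 2-acetate 1-[(2Z)-2-methylbut-2-enoate] | C=C(C)[C@H]1C[C@H](Cl)[C@@](C)(O)[C@@H](OC(C)=O)[C@H]1OC(=O)/C(C)=C\C | intermediate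
16 | (1S,2S,3S,4S,6R)-4-chloro-6-(3-hydroxyprop-1-en-2-yl)-3-methylcyclohexane-1,2,3-triol 2-acetate 1-[(2Z)-2-methylbut-2-enoate] | C=C(CO)[C@H]1C[C@H](Cl)[C@@](C)(O)[C@@H](OC(C)=O)[C@H]1OC(=O)/C(C)=C\C | intermediate (not isolated)
17 | (1S,2S,3S,4S,6R)-4-chloro-3-methyl-6-(3-oxoprop-1-en-2-yl)cyclohexane-1,2,3-triol 2-acetate 1-[(2Z)-2-methylbut-2-enoate] | C=C(C=O)[C@H]1C[C@H](Cl)[C@@](C)(O)[C@@H](OC(C)=O)[C@H]1OC(=O)/C(C)=C\C | intermediate
18 | 2-allyl-4,4,5,5-tetramethyl-1,3,2-dioxaborolane | C=CCB1OC(C)(C)C(C)(C)O1 | starting material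
19 | (1S,2S,3S,4S,6R)-4-chloro-6-[(3S)-3-hydroxyhexa-1,5-dien-2-yl]-3-methylcyclohexane-1,2,3-triol 2-acetate 1-[(2Z)-2-methylbut-2-enoate] | C=C([C@H](CC=C)O)[C@H]1C[C@H](Cl)[C@@](C)(O)[C@@H](OC(C)=O)[C@H]1OC(=O)/C(C)=C\C | intermediate
20 | (1S,2S,3S,4S,6R)-4-chloro-3-methyl-6-[(3S)-3-{[(2Z)-2-methylbut-2-enoyl]oxy}hexa-1,5-dien-2-yl]cyclohexane-1,2,3-triol 2-acetate 1-[(2Z)-2-methylbut-2-enoate] | C=C([C@H](CC=C)OC(=O)/C(C)=C\C)[C@H]1C[C@H](Cl)[C@@](C)(O)[C@@H](OC(C)=O)[C@H]1OC(=O)/C(C)=C\C | intermediate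
21 | 2-methylbut-2-ene | CC=C(C)C | starting material
22 | (1S,2S,3S,4S,6R)-4-chloro-3-methyl-6-[(3S)-6-methyl-3-{[(2Z)-2-methylbut-2-enoyl]oxy}hepta-1,5-dien-2-yl]cyclohexane-1,2,3-triol 2-acetate 1-[(2Z)-2-methylbut-2-enoate] | C=C([C@H](CC=C(C)C)OC(=O)/C(C)=C\C)[C@H]1C[C@H](Cl)[C@@](C)(O)[C@@H](OC(C)=O)[C@H]1OC(=O)/C(C)=C\C | intermediate
23 | CNP0223769.1, (1S,2S,3S,4S,6R)-4-chloro-6-[(3S,5R)-5,6-dihydroxy-6-methyl-3-{[(2Z)-2-methylbut-2-enoyl]oxy}hept-1-en-2-yl]-3-methylcyclohexane-1,2,3-triol 2-acetate 1-[(2Z)-2-methylbut-2-enoate] | C=C([C@H](C[C@@H](O)C(C)(C)O)OC(=O)/C(C)=C\C)[C@H]1C[C@H](Cl)[C@@](C)(O)[C@@H](OC(C)=O)[C@H]1OC(=O)/C(C)=C\C | target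

**Step count and risks**
Total step count: 15. Longest linear sequence: 15 steps (from 1).

Steps most likely to fail:

1. Step 6. What may go wrong: poor facial selectivity at the aldehyde next to the isopropenyl-bearing carbon (diol formed trans to that group), or loss of the enal ketyl to intermolecular coupling or over-reduction before the ring closes. The fallback sets out from 6 and returns at 11; it fixes the chlorohydrin in the open chain first and lets its tertiary hydroxyl template the same bond formation. The hydroxyl of 6 would be silylated (TBSCl, imidazole) to ethyl (2Z,5R)-5-{[tert-butyl(dimethyl)silyl]oxymethyl}-2,6-dimethylhepta-2,6-dienoate F1. DIBAL-H would give (2Z,5R)-5-{[tert-butyl(dimethyl)silyl]oxymethyl}-2,6-dimethylhepta-2,6-dien-1-ol F2. Sharpless asymmetric epoxidation (Ti(OiPr)4, L-(+)-diisopropyl tartrate, t-BuOOH, −20 °C) would give [(2S,3R)-3-[(2R)-2-{[tert-butyl(dimethyl)silyl]oxymethyl}-3-methylbut-3-en-1-yl]-2-methyloxiran-2-yl]methanol F3. Et2NH2Cl with Ti(OiPr)4 would open it at the distal carbon to (2S,3S,5R)-6-{[tert-butyl(dimethyl)silyl]oxy}-3-chloro-2-methyl-5-(prop-1-en-2-yl)hexane-1,2-diol F4. HF·pyridine would give (2S,3S,5R)-3-chloro-2-methyl-5-(prop-1-en-2-yl)hexane-1,2,6-triol F5. Swern oxidation would give the hydroxy dialdehyde, which rests as its six-membered lactol (2S,3S,5R)-3-chloro-6-hydroxy-2-methyl-5-(prop-1-en-2-yl)oxane-2-carbaldehyde F6. SmI2 in THF would then close the same bond on the open form: the free tertiary hydroxyl and the two new oxygens share one trivalent samarium (axial–equatorial–axial triol) and the axial chlorine disfavours the other diol face, so 11 should form directly and steps 7 and 8 are not needed.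

2. Step 9. What may go wrong: insufficient regioselectivity between the two secondary hydroxyls, or migration of the acetyl group between the cis oxygens (also during the heating of step 10). The fallback sets out from 11 and returns at 15; it replaces direct differentiation by a temporary silyl group. TESCl (1.05 equiv) and imidazole at −20 °C would silylate the less hindered equatorial C5 hydroxyl to (1S,2S,3S,4S,6R)-4-chloro-3-methyl-6-(prop-1-en-2-yl)-2-[(triethylsilyl)oxy]cyclohexane-1,3-diol F7. Mixed-anhydride angeloylation of the C6 hydroxyl would give its 1-[(2Z)-2-methylbut-2-enoate] F8. HF·pyridine would free the C5 hydroxyl to give (1S,2S,3S,4S,6R)-4-chloro-3-methyl-6-(prop-1-en-2-yl)cyclohexane-1,2,3-triol 1-[(2Z)-2-methylbut-2-enoate] F9. Ac2O in pyridine would then acetylate the only free secondary hydroxyl to give 15.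

3. Step 15. What may go wrong: insufficient chemoselectivity among the four alkenes, low face selectivity at the remote prenyl alkene, or closure of the chlorohydrin to the epoxide if the medium turns basic. The fallback sets out from 17 and returns at 23; it builds the side-chain diol by aldol addition and 1,3-syn reduction instead of allylation, metathesis and dihydroxylation. The boron enolate of 3-methyl-3-[(triethylsilyl)oxy]butan-2-one (made from commercial 3-hydroxy-3-methylbutan-2-one and TESCl) would be generated with Ipc2BCl (the antipode that adds to the Si face of the aldehyde) and Et3N, and would add to 17 to give the (8S)-β-hydroxy ketone (C8 hydroxyl, C10 ketone, C11 triethylsilyl ether) F10. Narasaka–Prasad reduction (Et2BOMe, NaBH4, THF/MeOH, −78 °C) would give the syn-1,3-diol (8S,10R) F11. Mixed-anhydride angeloylation would take place at the C8 hydroxyl, the C10 hydroxyl being shielded by the neighbouring silyloxy-bearing quaternary carbon, to give the C8 angelate F12. HF·pyridine would remove the triethylsilyl group to give 23.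

**Further compounds**
F1 | step 6 | ethyl (2Z,5R)-5-{[tert-butyl(dimethyl)silyl]oxymethyl}-2,6-dimethylhepta-2,6-dienoate | C=C(C)[C@@H](C/C=C(C)\C(=O)OCC)CO[Si](C)(C)C(C)(C)C
F2 | step 6 | (2Z,5R)-5-{[tert-butyl(dimethyl)silyl]oxymethyl}-2,6-dimethylhepta-2,6-dien-1-ol | C=C(C)[C@@H](C/C=C(C)\CO)CO[Si](C)(C)C(C)(C)C
F3 | step 6 | [(2S,3R)-3-[(2R)-2-{[tert-butyl(dimethyl)silyl]oxymethyl}-3-methylbut-3-en-1-yl]-2-methyloxiran-2-yl]methanol | C=C(C)[C@@H](C[C@H]1O[C@@]1(C)CO)CO[Si](C)(C)C(C)(C)C
F4 | step 6 | (2S,3S,5R)-6-{[tert-butyl(dimethyl)silyl]oxy}-3-chloro-2-methyl-5-(prop-1-en-2-yl)hexane-1,2-diol | C=C(C)[C@@H](C[C@H](Cl)[C@@](C)(O)CO)CO[Si](C)(C)C(C)(C)C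
F5 | step 6 | (2S,3S,5R)-3-chloro-2-methyl-5-(prop-1-en-2-yl)hexane-1,2,6-triol | C=C(C)[C@@H](C[C@H](Cl)[C@@](C)(O)CO)CO
F6 | step 6 | (2S,3S,5R)-3-chloro-6-hydroxy-2-methyl-5-(prop-1-en-2-yl)oxane-2-carbaldehyde (both anomers) | C=C(C)[C@H]1C[C@H](Cl)[C@](C)(C=O)OC1O
F7 | step 9 | (1S,2S,3S,4S,6R)-4-chloro-3-methyl-6-(prop-1-en-2-yl)-2-[(triethylsilyl)oxy]cyclohexane-1,3-diol | C=C(C)[C@H]1C[C@H](Cl)[C@@](C)(O)[C@@H](O[Si](CC)(CC)CC)[C@H]1O
F8 | step 9 | (1S,2S,3S,4S,6R)-4-chloro-3-hydroxy-3-methyl-6-(prop-1-en-2-yl)-2-[(triethylsilyl)oxy]cyclohexyl (2Z)-2-methylbut-2-enoate | C=C(C)[C@H]1C[C@H](Cl)[C@@](C)(O)[C@@H](O[Si](CC)(CC)CC)[C@H]1OC(=O)/C(C)=C\C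
F9 | step 9 | (1S,2S,3S,4S,6R)-4-chloro-3-methyl-6-(prop-1-en-2-yl)cyclohexane-1,2,3-triol 1-[(2Z)-2-methylbut-2-enoate] | C=C(C)[C@H]1C[C@H](Cl)[C@@](C)(O)[C@@H](O)[C@H]1OC(=O)/C(C)=C\C
F10 | step 15 | (1S,2S,3S,4S,6R)-4-chloro-6-[(3S)-3-hydroxy-6-methyl-5-oxo-6-[(triethylsilyl)oxy]hept-1-en-2-yl]-3-methylcyclohexane-1,2,3-triol 2-acetate 1-[(2Z)-2-methylbut-2-enoate] | C=C([C@H](CC(=O)C(C)(C)O[Si](CC)(CC)CC)O)[C@H]1C[C@H](Cl)[C@@](C)(O)[C@@H](OC(C)=O)[C@H]1OC(=O)/C(C)=C\C
F11 | step 15 | (1S,2S,3S,4S,6R)-4-chloro-6-[(3S,5R)-3,5-dihydroxy-6-methyl-6-[(triethylsilyl)oxy]hept-1-en-2-yl]-3-methylcyclohexane-1,2,3-triol 2-acetate 1-[(2Z)-2-methylbut-2-enoate] | C=C([C@H](C[C@@H](O)C(C)(C)O[Si](CC)(CC)CC)O)[C@H]1C[C@H](Cl)[C@@](C)(O)[C@@H](OC(C)=O)[C@H]1OC(=O)/C(C)=C\C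
F12 | step 15 | (1S,2S,3S,4S,6R)-4-chloro-6-[(3S,5R)-5-hydroxy-6-methyl-3-{[(2Z)-2-methylbut-2-enoyl]oxy}-6-[(triethylsilyl)oxy]hept-1-en-2-yl]-3-methylcyclohexane-1,2,3-triol 2-acetate 1-[(2Z)-2-methylbut-2-enoate] | C=C([C@H](C[C@@H](O)C(C)(C)O[Si](CC)(CC)CC)OC(=O)/C(C)=C\C)[C@H]1C[C@H](Cl)[C@@](C)(O)[C@@H](OC(C)=O)[C@H]1OC(=O)/C(C)=C\C
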